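**Retrosynthetic overview**

- Target 15 comes from bis-silyl diketone 14 by fluoride desilylation; 14 comes from C-acylation of the acetyl enolate of ring-A ketone 10 with 4-silyloxybenzoyl chloride 13 (ring B is bought as 4-hydroxybenzoic acid 11).
- 10 comes from O-methylation of the single free, hydrogen-bonded 2'-OH of acetophenone 9.
- 9 comes from a Diels–Alder benzannulation of siloxydiene 5 with but-3-yn-2-one 6, forming C1'–C2' and C5'–C6'; ring A is the only ring that is built.
- Feature used: ring A carries C2'–OMe and C4'–OH meta to each other, the prenyl group on C3' between them, and H on C5'/C6'. This is the oxygen pattern of an acetoacetate-derived 1,3-dioxygenated diene bearing prenyl on its central carbon; C1' and C6' come from the ynone.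
- 5 comes from methyl acetoacetate 1 and prenyl bromide 2 by C-alkylation, ketone O-silylation, and γ-deprotonation with ester O-silylation.

Key step: step 4

Remark: the target is drawn as the diketo tautomer; it is expected to equilibrate with its hydrogen-bonded keto-enol form, which is the same compound. Enol ether 4 and diene 5 are used as geometric mixtures (one isomer drawn), since this geometry is lost in step 4.

**Route**

Step 1
Reactants: 1 methyl acetoacetate; 2 prenyl bromide (1-bromo-3-methylbut-2-ene)
Product: 3 methyl 2-acetyl-5-methylhex-4-enoate (racemic)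
Conditions: 1 (1.5 equiv), NaH (1.2 equiv), THF, 0 °C; then 2 (1.0 equiv), 0 °C → rt
Reagents that add atoms: none
Why: C-alkylation of the sodium enolate of a β-keto ester with a primary allylic bromide (acetoacetic ester alkylation) should give the mono-prenyl product by direct SN2 displacement, the excess of enolate suppressing dialkylation.

Step 2
Reactants: 3 methyl 2-acetyl-5-methylhex-4-enoate
Product: 4 methyl 3-(tert-butyldimethylsilyloxy)-2-(3-methylbut-2-enyl)but-2-enoate (E/Z mixture expected; E isomer drawn)
Conditions: TBSOTf (1.2 equiv), Et3N (2 equiv), CH2Cl2, 0 °C → rt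
Reagents that add atoms: tert-butyldimethylsilyl trifluoromethanesulfonate, CC(C)(C)[Si](C)(C)OS(=O)(=O)C(F)(F)F
Why: Soft enolisation and O-silylation of the β-keto ester with a silyl triflate and a tertiary amine should give the ketone-derived conjugated silyl enol ether, placing the robust tert-butyldimethylsilyl group on the oxygen that becomes the C4' oxygen.

Step 3
Reactants: 4 methyl 3-(tert-butyldimethylsilyloxy)-2-(3-methylbut-2-enyl)but-2-enoate
Product: 5 (1Z)-3-(tert-butyldimethylsilyloxy)-1-methoxy-2-(3-methylbut-2-enyl)-1-(trimethylsilyloxy)buta-1,3-diene (one ketene acetal geometry drawn)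
Conditions: LiN(iPr)2 (1.15 equiv), THF, −78 °C; Me3SiCl (1.3 equiv), −78 °C → rt; concentrate, pentane, filter under argon; used crude
Reagents that add atoms: chlorotrimethylsilane, C[Si](C)(C)Cl
Why: Deprotonation of the β-silyloxy enoate at its γ-methyl group gives the ester dienolate, which the hard silyl chloride traps on oxygen, as in the standard second stage of the preparation of 1-alkoxy-1,3-bis(silyloxy)buta-1,3-dienes, a class in which congeners with an alkyl group on the central carbon are known.

Step 4
Reactants: 5 (1Z)-3-(tert-butyldimethylsilyloxy)-1-methoxy-2-(3-methylbut-2-enyl)-1-(trimethylsilyloxy)buta-1,3-diene; 6 but-3-yn-2-one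
Product: 9 1-[4-(tert-butyldimethylsilyloxy)-2-hydroxy-3-(3-methylbut-2-enyl)phenyl]ethanone, via cyclohexa-1,4-diene cycloadduct 7 (not isolated), via aryl trimethylsilyl ether 8 (not isolated)
Conditions: 5 (crude, 1.0 equiv), 6 (1.5 equiv), PhMe, −78 °C → rt (45 °C if aromatisation is incomplete); then 0.5 M HCl, THF, 0 °C, short contact
Reagents that add atoms: none
Why: The CH2 terminus of 5, the most nucleophilic carbon of this vinylogous silyl ketene acetal, bonds to the unsubstituted β-carbon of ynone 6 and the ketene acetal carbon bonds to the acetyl-bearing α-carbon, either in an asynchronous concerted Diels–Alder (4+2) cycloaddition or by Mukaiyama–Michael addition followed by 6-exo-trig closure of the allenolate carbon onto the oxocarbenium ion, and both paths form the same two bonds (C5'–C6' and C1'–C2') and close ring A as a six-membered carbocycle. The closest known reaction type is the Diels–Alder benzannulation of 1-alkoxy-1,3-bis(silyloxy)buta-1,3-dienes with acetylenic ketones and esters to resorcinol derivatives. Cycloadduct 7 is a cyclohexa-1,4-diene whose C2' mixed silyl ketal ionises with loss of methanol to a silyloxy-stabilised arenium ion, which loses a proton from C5' to give aryl silyl ether 8, and brief dilute acid then cleaves only the labile trimethylsilyl ether to leave the hydrogen-bonded phenol 9 with the tert-butyldimethylsilyl ether intact. The single stereocentre created (the ketal carbon of 7) disappears on aromatisation, so no stereocontrol is needed. The selectivity required is regiochemical, acetyl ortho to the C2' oxygen and para to the C4' silyloxy group, and it is secured by the polarisation of the two partners, while the prenyl group, carried on the central diene carbon, can only end up at C3' between the two oxygens, which emerge differently capped.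

Step 5
Reactants: 9 1-[4-(tert-butyldimethylsilyloxy)-2-hydroxy-3-(3-methylbut-2-enyl)phenyl]ethanone
Product: 10 1-[4-(tert-butyldimethylsilyloxy)-2-methoxy-3-(3-methylbut-2-enyl)phenyl]ethanone
Conditions: MeOH (3 equiv), PPh3 (1.5 equiv), DIAD (1.5 equiv), THF, 0 °C → rt
Reagents that add atoms: methanol, CO
Why: In this Mitsunobu etherification the phenol, acidified by the ortho acetyl group, protonates the phosphine–azodicarboxylate betaine and its phenoxide is methylated by the methoxyphosphonium ion under neutral conditions that spare the aryl silyl ether, and as the only free hydroxyl it has no competitor.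

Step 6
Reactants: 11 4-hydroxybenzoic acid
Product: 12 tert-butyldimethylsilyl 4-(tert-butyldimethylsilyloxy)benzoate
Conditions: TBSCl (2.3 equiv), imidazole (5 equiv), DMF, rt
Reagents that add atoms: tert-butyldimethylsilyl chloride, CC(C)(C)[Si](C)(C)Cl
Why: Imidazole-promoted silylation converts both the phenol and the carboxylic acid into their tert-butyldimethylsilyl derivatives.

Step 7
Reactants: 12 tert-butyldimethylsilyl 4-(tert-butyldimethylsilyloxy)benzoate
Product: 13 4-(tert-butyldimethylsilyloxy)benzoyl chloride
Conditions: (COCl)2 (1.2 equiv), DMF (cat.), CH2Cl2, 0 °C → rt; volatiles and TBSCl removed under high vacuum; used crude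
Reagents that add atoms: oxalyl chloride, ClC(=O)C(=O)Cl
Why: A silyl ester reacts with the chloroiminium (Vilsmeier) species from oxalyl chloride and catalytic DMF to give the acid chloride with release of the silyl chloride and no HCl, so the aryl silyl ether is retained.

Step 8
Reactants: 10 1-[4-(tert-butyldimethylsilyloxy)-2-methoxy-3-(3-methylbut-2-enyl)phenyl]ethanone; 13 4-(tert-butyldimethylsilyloxy)benzoyl chloride
Product: 14 1-[4-(tert-butyldimethylsilyloxy)-2-methoxy-3-(3-methylbut-2-enyl)phenyl]-3-[4-(tert-butyldimethylsilyloxy)phenyl]propane-1,3-dione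
Conditions: LiN(SiMe3)2 (2.2 equiv), THF, −78 °C; then 13 (1.1 equiv), −78 → −20 °C; sat. aq NH4Cl
Reagents that add atoms: none
Why: This crossed Claisen-type C-acylation of the lithium enolate of a methyl ketone (the only enolisable position of 10) with an acid chloride should stop at the diketone because the second equivalent of base converts the product into its chelated lithium diketonate, and aryl silyl ethers tolerate the amide base at low temperature.

Step 9
Reactants: 14 1-[4-(tert-butyldimethylsilyloxy)-2-methoxy-3-(3-methylbut-2-enyl)phenyl]-3-[4-(tert-butyldimethylsilyloxy)phenyl]propane-1,3-dione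
Product: 15 1-[4-hydroxy-2-methoxy-3-(3-methylbut-2-enyl)phenyl]-3-(4-hydroxyphenyl)propane-1,3-dione (target)
Conditions: Bu4NF (2.5 equiv), AcOH (2.5 equiv), THF, 0 °C → rt
Reagents that add atoms: none
Why: Fluoride cleaves both aryl silyl ethers through formation of the strong Si–F bond, and the acetic acid buffer keeps the β-diketone and the phenols protonated so that neither retro-Claisen cleavage nor cyclisation of the prenyl group onto the C4' oxygen is expected.

**Compound list**

1 | methyl acetoacetate (methyl 3-oxobutanoate) | CC(=O)CC(=O)OC | starting material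
2 | prenyl bromide (1-bromo-3-methylbut-2-ene) | CC(C)=CCBr | starting material
3 | methyl 2-acetyl-5-methylhex-4-enoate (racemic) | CC(=O)C(CC=C(C)C)C(=O)OC | intermediate
4 | methyl (E)-3-(tert-butyldimethylsilyloxy)-2-(3-methylbut-2-enyl)but-2-enoate (E/Z mixture expected, E drawn) | COC(=O)/C(CC=C(C)C)=C(\C)O[Si](C)(C)C(C)(C)C | intermediate
5 | (1Z)-3-(tert-butyldimethylsilyloxy)-1-methoxy-2-(3-methylbut-2-enyl)-1-(trimethylsilyloxy)buta-1,3-diene (one ketene acetal geometry drawn) | C=C(O[Si](C)(C)C(C)(C)C)/C(CC=C(C)C)=C(/OC)O[Si](C)(C)C | intermediate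
6 | but-3-yn-2-one | CC(=O)C#C | starting material
7 | 1-[4-(tert-butyldimethylsilyloxy)-6-methoxy-5-(3-methylbut-2-enyl)-6-(trimethylsilyloxy)cyclohexa-1,4-dien-1-yl]ethanone (racemic, not isolated) | CC(=O)C1=CCC(O[Si](C)(C)C(C)(C)C)=C(CC=C(C)C)C1(OC)O[Si](C)(C)C | intermediate
8 | 1-[4-(tert-butyldimethylsilyloxy)-3-(3-methylbut-2-enyl)-2-(trimethylsilyloxy)phenyl]ethanone (not isolated) | CC(=O)c1ccc(O[Si](C)(C)C(C)(C)C)c(CC=C(C)C)c1O[Si](C)(C)C | intermediate
9 | 1-[4-(tert-butyldimethylsilyloxy)-2-hydroxy-3-(3-methylbut-2-enyl)phenyl]ethanone | CC(=O)c1ccc(O[Si](C)(C)C(C)(C)C)c(CC=C(C)C)c1O | intermediate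
10 | 1-[4-(tert-butyldimethylsilyloxy)-2-methoxy-3-(3-methylbut-2-enyl)phenyl]ethanone | CC(=O)c1ccc(O[Si](C)(C)C(C)(C)C)c(CC=C(C)C)c1OC | intermediate
11 | 4-hydroxybenzoic acid | OC(=O)c1ccc(O)cc1 | starting material
12 | tert-butyldimethylsilyl 4-(tert-butyldimethylsilyloxy)benzoate | CC(C)(C)[Si](C)(C)OC(=O)c1ccc(O[Si](C)(C)C(C)(C)C)cc1 | intermediate
13 | 4-(tert-butyldimethylsilyloxy)benzoyl chloride | O=C(Cl)c1ccc(O[Si](C)(C)C(C)(C)C)cc1 | intermediate
14 | 1-[4-(tert-butyldimethylsilyloxy)-2-methoxy-3-(3-methylbut-2-enyl)phenyl]-3-[4-(tert-butyldimethylsilyloxy)phenyl]propane-1,3-dione | COc1c(C(=O)CC(=O)c2ccc(O[Si](C)(C)C(C)(C)C)cc2)ccc(O[Si](C)(C)C(C)(C)C)c1CC=C(C)C | intermediate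
15 | 1-[4-hydroxy-2-methoxy-3-(3-methylbut-2-enyl)phenyl]-3-(4-hydroxyphenyl)propane-1,3-dione | COc1c(C(=O)CC(=O)c2ccc(O)cc2)ccc(O)c1CC=C(C)C | target

**Step count and risks**

Total steps: 9. Longest linear sequence: 7 (steps 1, 2, 3, 4, 5, 8, 9); steps 6 and 7 form the short ring-B branch.

Steps most likely to fail:

1. Step 4 (benzannulation). The crowded, acid-sensitive diene may be lost by protodesilylation or ynone oligomerisation before it adds. Alternatively the Michael-type adduct may fail to close and aromatise cleanly, or the silyl enol ether may hydrolyse before aromatisation and erase the difference between the two oxygens. Should the ketal expel silanol instead of methanol, the product would be 10 itself, which is harmless. The fallback abandons ring construction and prenylates a bought ring A. It sets out from prenyl bromide 2 and commercial 1-(2,4-dihydroxyphenyl)ethanone F1. C-alkylation of the phenoxide of F1 with 2 (KOH, H2O, rt) is directed to the carbon between the two oxygens and gives 1-[2,4-dihydroxy-3-(3-methylbut-2-enyl)phenyl]ethanone F2. Selectivity over C5 and over oxygen is expected to be imperfect, so chromatographic separation is foreseen. Silylation of F2 (TBSCl 1.05 equiv, imidazole, CH2Cl2, 0 °C) should touch only the 4-OH, because the 2-OH is tied up in the hydrogen bond to the acetyl group. The fallback comes back to the route at 9.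

2. Step 8 (acylation of the ketone enolate). O-Acylation to the enol ester, a second acylation of the product enolate, or attack of the amide base on the acid chloride may erode the C-acylation. The fallback builds the diketone in two redox stages and sets out from 10. Its lithium enolate (LiN(iPr)2, THF, −78 °C) undergoes aldol addition to commercial 4-(tert-butyldimethylsilyloxy)benzaldehyde F3. This gives 1-[4-(tert-butyldimethylsilyloxy)-2-methoxy-3-(3-methylbut-2-enyl)phenyl]-3-[4-(tert-butyldimethylsilyloxy)phenyl]-3-hydroxypropan-1-one F4 (racemic). Oxidation of the benzylic β-hydroxy ketone with 2-iodoxybenzoic acid (EtOAc, 70 °C) gives the diketone. The fallback comes back to the route at 14.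

3. Step 3 (mixed silyl diene). Deprotonation of the crowded tetrasubstituted silyloxy enoate may be incomplete or misdirected to the doubly allylic CH2 of the prenyl group, silylation may occur on carbon, or the mixed diene may hydrolyse during isolation. The fallback postpones the differentiation of the two oxygens until after ring formation and sets out from 3. Silylation with Me3SiCl/Et3N gives methyl 3-(trimethylsilyloxy)-2-(3-methylbut-2-enyl)but-2-enoate F5. Treatment with LiN(iPr)2 then Me3SiCl (THF, −78 °C) gives 1-methoxy-2-(3-methylbut-2-enyl)-1,3-bis(trimethylsilyloxy)buta-1,3-diene F6, a member of the directly precedented class of 2-alkyl bis(trimethylsilyloxy) dienes. Addition of F6 to 6 (PhMe, −78 °C → rt) gives 1-[6-methoxy-5-(3-methylbut-2-enyl)-4,6-bis(trimethylsilyloxy)cyclohexa-1,4-dien-1-yl]ethanone F7. Work-up with 1 M HCl in THF strips methanol and both trimethylsilyl groups from F7 to give the diol F2 described above. Chelation-controlled monosilylation of F2 (TBSCl, imidazole, CH2Cl2, 0 °C) then follows. The fallback comes back to the route at 9.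

**Further compounds**

F1 | step 4 | 1-(2,4-dihydroxyphenyl)ethanone | CC(=O)c1ccc(O)cc1O
F2 | step 4 | 1-[2,4-dihydroxy-3-(3-methylbut-2-enyl)phenyl]ethanone | CC(=O)c1ccc(O)c(CC=C(C)C)c1O
F3 | step 8 | 4-(tert-butyldimethylsilyloxy)benzaldehyde | O=Cc1ccc(O[Si](C)(C)C(C)(C)C)cc1
F4 | step 8 | 1-[4-(tert-butyldimethylsilyloxy)-2-methoxy-3-(3-methylbut-2-enyl)phenyl]-3-[4-(tert-butyldimethylsilyloxy)phenyl]-3-hydroxypropan-1-one (racemic) | COc1c(C(=O)CC(O)c2ccc(O[Si](C)(C)C(C)(C)C)cc2)ccc(O[Si](C)(C)C(C)(C)C)c1CC=C(C)C
F5 | step 3 | methyl (E)-3-(trimethylsilyloxy)-2-(3-methylbut-2-enyl)but-2-enoate (E/Z mixture expected, E drawn) | COC(=O)/C(CC=C(C)C)=C(\C)O[Si](C)(C)C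
F6 | step 3 | (1Z)-1-methoxy-2-(3-methylbut-2-enyl)-1,3-bis(trimethylsilyloxy)buta-1,3-diene (one ketene acetal geometry drawn) | C=C(O[Si](C)(C)C)/C(CC=C(C)C)=C(/OC)O[Si](C)(C)C
F7 | step 3 | 1-[6-methoxy-5-(3-methylbut-2-enyl)-4,6-bis(trimethylsilyloxy)cyclohexa-1,4-dien-1-yl]ethanone (racemic) | CC(=O)C1=CCC(O[Si](C)(C)C)=C(CC=C(C)C)C1(OC)O[Si](C)(C)C
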